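Ring A is disconnected at the C4a–C5 bond. Its oxygen pattern (O1 on C8a, hydroxyls on C5 and C7) with the C4 ketone on C4a is that of a folded 3,5,7-tricarbonyl ester, so an intramolecular Claisen acylation of C4a by a C5 ester closes ring A and aromatises it in one operation, with no regiochemical choice. The precursor is a (2S)-2-aryl-2,3-dihydropyran-4-one (ring C complete, C2 set by asymmetric transfer hydrogenation) whose C6, the future C8a, carries a CH(prenyl)–CO–CH2–CO2Me chain. It is assembled from an (S)-β-silyloxy Weinreb amide and a prenylated keto-dioxinone, so C2, O1 and the C8 prenyl group are fixed before ring A exists.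

Key step: step 11

Remark: the prenyl-bearing sp3 carbon (future C8) in 14–19 is an uncontrolled, easily enolised centre, so these compounds are carried as mixtures there and drawn as single keto tautomers; the centre vanishes when ring A becomes aromatic.

Step 1
Reactants: 1 3-bromo-4-methoxybenzaldehyde; 2 4-bromo-2-methylbut-1-ene
Product: 4 4-methoxy-3-(3-methylbut-3-en-1-yl)benzaldehyde, via (3-methylbut-3-en-1-yl)zinc bromide 3 (not isolated)
Conditions: 2, Zn dust, LiCl, THF, 50 °C; then 1, Pd(OAc)2 (2 mol%), SPhos (4 mol%), THF, 23 °C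
Reagents that add atoms: none
Why: Zinc insertion into the primary bromide and Negishi coupling with the aryl bromide should work because alkylzinc halides transmetalate to arylpalladium faster than they add to an aldehyde and the SPhos ligand lets reductive elimination outrun β-hydride elimination, so the terminal alkene stays where it is.

Step 2
Reactants: 4 4-methoxy-3-(3-methylbut-3-en-1-yl)benzaldehyde; 5 N-methoxy-N-methylacetamide
Product: 6 rac-3-hydroxy-N-methoxy-3-[4-methoxy-3-(3-methylbut-3-en-1-yl)phenyl]-N-methylpropanamide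
Conditions: 5, LiN(iPr)2, THF, −78 °C; then 4, −78 °C; AcOH
Reagents that add atoms: none
Why: Aldol addition of the lithium enolate of the Weinreb acetamide to an aromatic aldehyde is fast at −78 °C and stops at the lithium aldolate; the carbinol centre is formed racemic and is erased in step 3.

Step 3
Reactants: 6 rac-3-hydroxy-N-methoxy-3-[4-methoxy-3-(3-methylbut-3-en-1-yl)phenyl]-N-methylpropanamide
Product: 7 N-methoxy-3-[4-methoxy-3-(3-methylbut-3-en-1-yl)phenyl]-N-methyl-3-oxopropanamide
Conditions: Dess–Martin periodinane, CH2Cl2, 0 to 23 °C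
Reagents that add atoms: none
Why: Dess–Martin oxidation converts the secondary benzylic alcohol into the aryl ketone under near-neutral conditions that do not touch the 1,1-disubstituted alkene or the N–O bond.

Step 4
Reactants: 7 N-methoxy-3-[4-methoxy-3-(3-methylbut-3-en-1-yl)phenyl]-N-methyl-3-oxopropanamide
Product: 8 (3S)-3-hydroxy-N-methoxy-3-[4-methoxy-3-(3-methylbut-3-en-1-yl)phenyl]-N-methylpropanamide
Conditions: RuCl[(S,S)-TsDPEN](p-cymene) (1 mol%), HCO2H–Et3N (5:2), DMF, 30 °C
Reagents that add atoms: none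
Why: Noyori–Ikariya asymmetric transfer hydrogenation: the (S,S)-TsDPEN ruthenium hydride reduces aryl ketones through an outer-sphere six-membered transition state to the S carbinol (priorities O > aryl > CH2 here), which sets the future C2, and it leaves isolated alkenes alone.

Step 5
Reactants: 8 (3S)-3-hydroxy-N-methoxy-3-[4-methoxy-3-(3-methylbut-3-en-1-yl)phenyl]-N-methylpropanamide
Product: 9 (3S)-N-methoxy-3-[4-methoxy-3-(3-methylbut-3-en-1-yl)phenyl]-N-methyl-3-(triethylsilyloxy)propanamide
Conditions: Et3SiCl, imidazole, CH2Cl2, 0 to 23 °C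
Reagents that add atoms: chlorotriethylsilane, CC[Si](Cl)(CC)CC
Why: Silyl ether formation with a silyl chloride and imidazole masks the alcohol for the enolate chemistry of step 8, and the TES group is labile enough to leave under the mild acid of step 9.

Step 6
Reactants: 10 2,2,6-trimethyl-4H-1,3-dioxin-4-one; 11 acetyl chloride
Product: 12 2,2-dimethyl-6-(2-oxopropyl)-4H-1,3-dioxin-4-one
Conditions: 10 (2 equiv), LiN(SiMe3)2 (2 equiv), THF, −78 °C; then 11 (1 equiv); AcOH
Reagents that add atoms: none
Why: Vinylogous Claisen acylation: the lithium dienolate of the dioxinone reacts with the acid chloride at its γ-carbon, and the second equivalent of dienolate takes up the more acidic product so that it is not acylated twice.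

Step 7
Reactants: 12 2,2-dimethyl-6-(2-oxopropyl)-4H-1,3-dioxin-4-one; 13 1-bromo-3-methylbut-2-ene (prenyl bromide)
Product: 14 2,2-dimethyl-6-(6-methyl-2-oxohept-5-en-3-yl)-4H-1,3-dioxin-4-one
Conditions: NaH (1.0 equiv), THF, 0 °C; then 13 (1.0 equiv), 0 to 23 °C
Reagents that add atoms: none
Why: SN2 C-alkylation of a stabilised enolate (the methylene lies between the ketone and the vinylogous ester of the dioxinone) with a soft allylic bromide puts the prenyl group on the future C8; the new centre is racemic and of no consequence.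

Step 8
Reactants: 14 2,2-dimethyl-6-(6-methyl-2-oxohept-5-en-3-yl)-4H-1,3-dioxin-4-one; 9 (3S)-N-methoxy-3-[4-methoxy-3-(3-methylbut-3-en-1-yl)phenyl]-N-methyl-3-(triethylsilyloxy)propanamide
Product: 15 6-[(10S)-10-[4-methoxy-3-(3-methylbut-3-en-1-yl)phenyl]-2-methyl-6,8-dioxo-10-(triethylsilyloxy)dec-2-en-5-yl]-2,2-dimethyl-4H-1,3-dioxin-4-one
Conditions: 14 (1.5 equiv), LiN(iPr)2 (3.0 equiv), THF, −78 °C; then 9, −78 to −40 °C; AcOH
Reagents that add atoms: none
Why: Dianion Claisen acylation: after the methine is deprotonated the second equivalent of amide base removes a methyl proton, the terminal carbanion is the most nucleophilic site, and the Weinreb amide holds the adduct as a chelated tetrahedral intermediate until the quench, so the 1,3-diketone forms without over-addition and the silyloxy-bearing centre is untouched.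

Step 9
Reactants: 15 6-[(10S)-10-[4-methoxy-3-(3-methylbut-3-en-1-yl)phenyl]-2-methyl-6,8-dioxo-10-(triethylsilyloxy)dec-2-en-5-yl]-2,2-dimethyl-4H-1,3-dioxin-4-one
Product: 17 6-{1-[(2S)-2-[4-methoxy-3-(3-methylbut-3-en-1-yl)phenyl]-4-oxo-3,4-dihydro-2H-pyran-6-yl]-4-methylpent-3-en-1-yl}-2,2-dimethyl-4H-1,3-dioxin-4-one, via hydroxy diketo-dioxinone 16 (not isolated)
Conditions: aq. HF (48%), MeCN, 0 to 23 °C
Reagents that add atoms: none
Why: Acid removes the TES group and the freed δ-hydroxyl adds to the ketone next to the prenyl-bearing carbon to give a six-membered hemiketal that loses water (cyclodehydration of a δ-hydroxy-β-diketone to a 2,3-dihydro-4H-pyran-4-one); the C2–O bond is never broken, so the S configuration is retained, and once ring C is closed the aldol mode of aromatisation is blocked.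

Step 10
Reactants: 17 6-{1-[(2S)-2-[4-methoxy-3-(3-methylbut-3-en-1-yl)phenyl]-4-oxo-3,4-dihydro-2H-pyran-6-yl]-4-methylpent-3-en-1-yl}-2,2-dimethyl-4H-1,3-dioxin-4-one
Product: 19 methyl 4-[(2S)-2-[4-methoxy-3-(3-methylbut-3-en-1-yl)phenyl]-4-oxo-3,4-dihydro-2H-pyran-6-yl]-7-methyl-3-oxooct-6-enoate, via acylketene 18 (not isolated)
Conditions: MeOH (20 equiv), toluene, 100 °C, sealed tube
Reagents that add atoms: methanol, CO
Why: Thermal retro-hetero-Diels–Alder loss of acetone from the dioxinone gives an acylketene that methanol captures as the methyl β-keto ester (standard dioxinone alcoholysis) under neutral conditions that endanger neither C2 nor the alkenes.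

Step 11
Reactants: 19 methyl 4-[(2S)-2-[4-methoxy-3-(3-methylbut-3-en-1-yl)phenyl]-4-oxo-3,4-dihydro-2H-pyran-6-yl]-7-methyl-3-oxooct-6-enoate
Product: 21 (2S)-5,7-dihydroxy-2-[4-methoxy-3-(3-methylbut-3-en-1-yl)phenyl]-8-(3-methylbut-2-en-1-yl)-2,3-dihydro-4H-chromen-4-one, via ring A triketone tautomer 20 (not isolated)
Conditions: KOtBu (1.1 equiv, added slowly), THF (0.02 M), argon, −40 to 20 °C; then AcOH
Reagents that add atoms: none
Why: Proposed new method: one equivalent of base removes the C8 proton (α to the C7 ketone and γ to the C4 carbonyl through C8a=C4a), and the resulting dienolate attacks the still-neutral C5 ester through C4a; loss of methoxide gives triketone 20, which enolises to the phloroglucinol and rests as its phenoxide until the acid quench. The closest known reaction types are the base-mediated Claisen cyclisation of 3,5,7-triketo esters to acylphloroglucinols and Lacey–Dieckmann closures, in which a stabilised enolate acylates on a methyl ester; neither has been shown with one ketone masked as a cyclic vinylogous ester. Ring A closes in a 6-(enolexo)-exo-trig acyl substitution. No stereocentre is formed: C2 lies outside the reacting π system and the C8 centre disappears on aromatisation. The step needs Claisen closure to win over aldol closure and the O1–C2 bond to stay intact: attack of C6 on C4 can only give a bridged aldolate that cannot dehydrate and so reverts, C8 cannot reach the ester (four-membered ring), and the 8-prenyl regiochemistry is fixed because O1 and the prenyl group already sit on C8a and C8. Holding the base at about one equivalent keeps the ester un-enolised in the reacting anion and leaves no strong base to deprotonate C3, which is what an E1cB opening to the chalcone and loss of the C2 configuration would require.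

Compound list
1 | 3-bromo-4-methoxybenzaldehyde | COc1ccc(C=O)cc1Br | starting material
2 | 4-bromo-2-methylbut-1-ene | C=C(C)CCBr | starting material
3 | (3-methylbut-3-en-1-yl)zinc bromide | C=C(C)CC[Zn]Br | intermediate (not isolated)
4 | 4-methoxy-3-(3-methylbut-3-en-1-yl)benzaldehyde | C=C(C)CCc1cc(C=O)ccc1OC | intermediate
5 | N-methoxy-N-methylacetamide | CC(=O)N(C)OC | starting material
6 | rac-3-hydroxy-N-methoxy-3-[4-methoxy-3-(3-methylbut-3-en-1-yl)phenyl]-N-methylpropanamide | C=C(C)CCc1cc(C(O)CC(=O)N(C)OC)ccc1OC | intermediate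
7 | N-methoxy-3-[4-methoxy-3-(3-methylbut-3-en-1-yl)phenyl]-N-methyl-3-oxopropanamide | C=C(C)CCc1cc(C(=O)CC(=O)N(C)OC)ccc1OC | intermediate
8 | (3S)-3-hydroxy-N-methoxy-3-[4-methoxy-3-(3-methylbut-3-en-1-yl)phenyl]-N-methylpropanamide | C=C(C)CCc1cc([C@@H](O)CC(=O)N(C)OC)ccc1OC | intermediate
9 | (3S)-N-methoxy-3-[4-methoxy-3-(3-methylbut-3-en-1-yl)phenyl]-N-methyl-3-(triethylsilyloxy)propanamide | C=C(C)CCc1cc([C@@H](O[Si](CC)(CC)CC)CC(=O)N(C)OC)ccc1OC | intermediate
10 | 2,2,6-trimethyl-4H-1,3-dioxin-4-one | CC1=CC(=O)OC(C)(C)O1 | starting material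
11 | acetyl chloride | CC(=O)Cl | starting material
12 | 2,2-dimethyl-6-(2-oxopropyl)-4H-1,3-dioxin-4-one | CC(=O)CC1=CC(=O)OC(C)(C)O1 | intermediate
13 | 1-bromo-3-methylbut-2-ene (prenyl bromide) | CC(C)=CCBr | starting material
14 | 2,2-dimethyl-6-(6-methyl-2-oxohept-5-en-3-yl)-4H-1,3-dioxin-4-one (racemic) | CC(=O)C(CC=C(C)C)C1=CC(=O)OC(C)(C)O1 | intermediate
15 | 6-[(10S)-10-[4-methoxy-3-(3-methylbut-3-en-1-yl)phenyl]-2-methyl-6,8-dioxo-10-(triethylsilyloxy)dec-2-en-5-yl]-2,2-dimethyl-4H-1,3-dioxin-4-one (mixture at chain C5) | C=C(C)CCc1cc([C@@H](O[Si](CC)(CC)CC)CC(=O)CC(=O)C(CC=C(C)C)C2=CC(=O)OC(C)(C)O2)ccc1OC | intermediate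
16 | 6-[(10S)-10-hydroxy-10-[4-methoxy-3-(3-methylbut-3-en-1-yl)phenyl]-2-methyl-6,8-dioxodec-2-en-5-yl]-2,2-dimethyl-4H-1,3-dioxin-4-one | C=C(C)CCc1cc([C@@H](O)CC(=O)CC(=O)C(CC=C(C)C)C2=CC(=O)OC(C)(C)O2)ccc1OC | intermediate (not isolated)
17 | 6-{1-[(2S)-2-[4-methoxy-3-(3-methylbut-3-en-1-yl)phenyl]-4-oxo-3,4-dihydro-2H-pyran-6-yl]-4-methylpent-3-en-1-yl}-2,2-dimethyl-4H-1,3-dioxin-4-one | C=C(C)CCc1cc([C@@H]2CC(=O)C=C(C(CC=C(C)C)C3=CC(=O)OC(C)(C)O3)O2)ccc1OC | intermediate
18 | 4-[(2S)-2-[4-methoxy-3-(3-methylbut-3-en-1-yl)phenyl]-4-oxo-3,4-dihydro-2H-pyran-6-yl]-7-methyl-3-oxoocta-1,6-dien-1-one (acylketene) | C=C(C)CCc1cc([C@@H]2CC(=O)C=C(C(CC=C(C)C)C(=O)C=C=O)O2)ccc1OC | intermediate (not isolated)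
19 | methyl 4-[(2S)-2-[4-methoxy-3-(3-methylbut-3-en-1-yl)phenyl]-4-oxo-3,4-dihydro-2H-pyran-6-yl]-7-methyl-3-oxooct-6-enoate | C=C(C)CCc1cc([C@@H]2CC(=O)C=C(C(CC=C(C)C)C(=O)CC(=O)OC)O2)ccc1OC | intermediate (key-step precursor)
20 | (2S)-2-[4-methoxy-3-(3-methylbut-3-en-1-yl)phenyl]-8-(3-methylbut-2-en-1-yl)-2,3-dihydro-4aH-chromene-4,5,7(6H)-trione | C=C(C)CCc1cc([C@@H]2CC(=O)C3C(=O)CC(=O)C(CC=C(C)C)=C3O2)ccc1OC | intermediate (not isolated)
21 | (2S)-5,7-dihydroxy-2-[4-methoxy-3-(3-methylbut-3-en-1-yl)phenyl]-8-(3-methylbut-2-en-1-yl)-2,3-dihydro-4H-chromen-4-one | C=C(C)CCc1cc([C@@H]2CC(=O)c3c(O)cc(O)c(CC=C(C)C)c3O2)ccc1OC | target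

Total step count: 11. Longest linear sequence: 9 steps (steps 1–5 and 8–11).

Steps most likely to fail

Step 11 (Proposed new method). The monoanion should rest mainly as the unreactive C6 enolate of the β-keto ester. Ring closure through the minor C8 dienolate may therefore be slower than condensation between molecules, or than a second deprotonation that switches the ester off. Prolonged contact with base could also open ring C through the C3 enolate and erode the C2 configuration. The fallback uses known chemistry, sets out from 4 and returns at 21 by the classical chalcone route with a final resolution. Commercial 1-(2,4,6-trihydroxyphenyl)ethanone is C-prenylated with 13 in aqueous KOH to 1-[2,4,6-trihydroxy-3-(3-methylbut-2-en-1-yl)phenyl]ethanone F1. MOMCl and iPr2NEt should take the para hydroxyl and the less hindered ortho hydroxyl and leave the hydrogen-bonded hydroxyl beside the prenyl group free, giving 1-[2-hydroxy-4,6-bis(methoxymethoxy)-3-(3-methylbut-2-en-1-yl)phenyl]ethanone F2. Claisen–Schmidt condensation of F2 with 4 (KOH, EtOH) gives (E)-1-[2-hydroxy-4,6-bis(methoxymethoxy)-3-(3-methylbut-2-en-1-yl)phenyl]-3-[4-methoxy-3-(3-methylbut-3-en-1-yl)phenyl]prop-2-en-1-one F3. NaOAc in refluxing EtOH closes ring C by oxa-Michael addition of the only free phenol, which sits next to the prenyl group, to rac-5,7-bis(methoxymethoxy)-2-[4-methoxy-3-(3-methylbut-3-en-1-yl)phenyl]-8-(3-methylbut-2-en-1-yl)-2,3-dihydro-4H-chromen-4-one F4. HCl in MeOH removes both MOM groups to the racemic flavanone F5, and preparative HPLC on a polysaccharide chiral stationary phase delivers 21.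

Step 8. Proton transfer from the α-methylene of the Weinreb amide to the strongly basic dianion, followed by β-elimination of the silanolate, or incomplete formation of the dianion from the substituted keto-dioxinone, would starve the C4–C4a bond formation. The fallback sets out from 9 and returns at 15 by aldol addition and oxidation in place of acyl substitution. iBu2AlH (THF, −78 °C) reduces the Weinreb amide to (3S)-3-[4-methoxy-3-(3-methylbut-3-en-1-yl)phenyl]-3-(triethylsilyloxy)propanal F6. The dianion of 14 should add to this aldehyde at −78 °C fast enough that carbonyl addition outruns proton transfer, giving 6-[(10S)-8-hydroxy-10-[4-methoxy-3-(3-methylbut-3-en-1-yl)phenyl]-2-methyl-6-oxo-10-(triethylsilyloxy)dec-2-en-5-yl]-2,2-dimethyl-4H-1,3-dioxin-4-one F7. Dess–Martin oxidation of the new carbinol then returns 15.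

Step 7. The ambident enolate of 12 may alkylate on oxygen or twice on carbon, so that the mono-C-prenyl compound is hard to obtain pure. The fallback sets out from 10 and returns at 14 by forming the two C–C bonds in the reverse order. γ-Alkylation of the lithium dienolate of 10 (LiN(iPr)2, THF–DMPU, −78 °C) with 13 gives 2,2-dimethyl-6-(4-methylpent-3-en-1-yl)-4H-1,3-dioxin-4-one F8, a step in which no β-dicarbonyl anion is involved. γ-Acetylation of the dienolate of F8 with 11 under the conditions of step 6 gives 14.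

Further compounds
F1 | step 11 | 1-[2,4,6-trihydroxy-3-(3-methylbut-2-en-1-yl)phenyl]ethanone | CC(=O)c1c(O)cc(O)c(CC=C(C)C)c1O
F2 | step 11 | 1-[2-hydroxy-4,6-bis(methoxymethoxy)-3-(3-methylbut-2-en-1-yl)phenyl]ethanone | CC(=O)c1c(OCOC)cc(OCOC)c(CC=C(C)C)c1O
F3 | step 11 | (E)-1-[2-hydroxy-4,6-bis(methoxymethoxy)-3-(3-methylbut-2-en-1-yl)phenyl]-3-[4-methoxy-3-(3-methylbut-3-en-1-yl)phenyl]prop-2-en-1-one | C=C(C)CCc1cc(/C=C/C(=O)c2c(OCOC)cc(OCOC)c(CC=C(C)C)c2O)ccc1OC
F4 | step 11 | rac-5,7-bis(methoxymethoxy)-2-[4-methoxy-3-(3-methylbut-3-en-1-yl)phenyl]-8-(3-methylbut-2-en-1-yl)-2,3-dihydro-4H-chromen-4-one | C=C(C)CCc1cc(C2CC(=O)c3c(OCOC)cc(OCOC)c(CC=C(C)C)c3O2)ccc1OC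
F5 | step 11 | rac-5,7-dihydroxy-2-[4-methoxy-3-(3-methylbut-3-en-1-yl)phenyl]-8-(3-methylbut-2-en-1-yl)-2,3-dihydro-4H-chromen-4-one | C=C(C)CCc1cc(C2CC(=O)c3c(O)cc(O)c(CC=C(C)C)c3O2)ccc1OC
F6 | step 8 | (3S)-3-[4-methoxy-3-(3-methylbut-3-en-1-yl)phenyl]-3-(triethylsilyloxy)propanal | C=C(C)CCc1cc([C@@H](O[Si](CC)(CC)CC)CC=O)ccc1OC
F7 | step 8 | 6-[(10S)-8-hydroxy-10-[4-methoxy-3-(3-methylbut-3-en-1-yl)phenyl]-2-methyl-6-oxo-10-(triethylsilyloxy)dec-2-en-5-yl]-2,2-dimethyl-4H-1,3-dioxin-4-one | C=C(C)CCc1cc([C@@H](O[Si](CC)(CC)CC)CC(O)CC(=O)C(CC=C(C)C)C2=CC(=O)OC(C)(C)O2)ccc1OC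
F8 | step 7 | 2,2-dimethyl-6-(4-methylpent-3-en-1-yl)-4H-1,3-dioxin-4-one | CC(C)=CCCC1=CC(=O)OC(C)(C)O1
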